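**Target (15):** fisetinidol-(4α→8)-fisetinidol, (2R,3S,4S)-2-(3,4-dihydroxyphenyl)-4-[(2R,3S)-2-(3,4-dihydroxyphenyl)-3,7-dihydroxy-3,4-dihydro-2H-chromen-8-yl]-3,4-dihydro-2H-chromene-3,7-diol. Upper ring C is 2,3-trans-3,4-trans; lower ring C' is 2,3-trans.

## Retrosynthetic overview

1. 15 ⇐ hexa-O-benzyl ether 14 by hydrogenolysis.
2. 14 ⇐ bis(flav-3-ene) 12 by double syn-hydroboration/oxidation anti to each ring B; this sets C3, C4 and C3' from C2 and C2'.
3. 12 ⇐ bis(aryl propargyl ether) 10 by a one-flask double 6-endo-dig gold hydroarylation that closes ring C' and then ring C; the 4→8 bond is already present as an aryl–alkyne bond.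
4. 10 ⇐ Sonogashira coupling (6 + 8) plus two stereoconvergent copper-catalysed propargylic etherifications of one racemic acetate 4, which set C2 and C2'.
5. Rings A, A', B and B' are bought: 3-(benzyloxy)phenol, 2-iodoresorcinol and 3,4-bis(benzyloxy)benzaldehyde.

Assumption: (R,R)-Ph-pybox is taken as the ligand enantiomer that gives the (S)-ethers; if the sense is opposite, (S,S)-Ph-pybox is used and nothing else changes.

## Route

**Step 1**
Reactants: 1 3,4-bis(benzyloxy)benzaldehyde; 2 ethynylmagnesium bromide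
Product: 4 rac-1-[3,4-bis(benzyloxy)phenyl]prop-2-yn-1-yl acetate, via bromomagnesium alkoxide 3 (not isolated)
Conditions: THF, 0 °C; then Ac2O, 0 °C → rt
Reagents that add atoms: acetic anhydride, CC(=O)OC(C)=O
Why: Grignard 1,2-addition of the acetylide to the aldehyde followed by in situ O-acylation of the magnesium alkoxide gives the racemic propargylic acetate, and no stereocontrol is needed because the next step is stereoconvergent.

**Step 2**
Reactants: 4 rac-1-[3,4-bis(benzyloxy)phenyl]prop-2-yn-1-yl acetate; 5 3-(benzyloxy)phenol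
Product: 6 1-(benzyloxy)-3-{[(1S)-1-[3,4-bis(benzyloxy)phenyl]prop-2-yn-1-yl]oxy}benzene
Conditions: Cu(MeCN)4BF4 (5 mol%), (R,R)-Ph-pybox (6 mol%), iPr2NEt (1.2 equiv), MeOH, −20 °C
Reagents that add atoms: none
Why: Copper-catalysed enantioselective propargylic etherification, in which the terminal alkyne and acetate give a copper allenylidene that erases the configuration of racemic 4 and the pybox complex directs phenoxide attack at the γ-carbon to one face, setting the (S) centre that becomes C2 of the upper unit.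

**Step 3**
Reactants: 7 2-iodoresorcinol (2-iodobenzene-1,3-diol)
Product: 8 3-(benzyloxy)-2-iodophenol
Conditions: BnBr (0.9 equiv), K2CO3, acetone, reflux (7 in excess, recovered)
Reagents that add atoms: benzyl bromide, BrCc1ccccc1
Why: Williamson mono-O-benzylation of a symmetrical diol run with the diol in excess, so the mono-ether dominates and is separated from recovered 7 and a little dibenzyl ether.

**Step 4**
Reactants: 6 1-(benzyloxy)-3-{[(1S)-1-[3,4-bis(benzyloxy)phenyl]prop-2-yn-1-yl]oxy}benzene; 8 3-(benzyloxy)-2-iodophenol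
Product: 9 3-(benzyloxy)-2-{(3R)-3-[3-(benzyloxy)phenoxy]-3-[3,4-bis(benzyloxy)phenyl]prop-1-yn-1-yl}phenol
Conditions: Pd(PPh3)2Cl2 (3 mol%), CuI (5 mol%), Et3N, THF, rt, degassed
Reagents that add atoms: none
Why: Sonogashira coupling at room temperature places the future C4–C8' bond at the carbon between the two oxygens of ring A', so the 4→8 regiochemistry is fixed by the iodine position, and the stereocentre is untouched (its descriptor becomes R only because the arylethynyl group now outranks ring B).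

**Step 5**
Reactants: 9 3-(benzyloxy)-2-{(3R)-3-[3-(benzyloxy)phenoxy]-3-[3,4-bis(benzyloxy)phenyl]prop-1-yn-1-yl}phenol; 4 rac-1-[3,4-bis(benzyloxy)phenyl]prop-2-yn-1-yl acetate (1.5 equiv)
Product: 10 1-(benzyloxy)-3-{[(1S)-1-[3,4-bis(benzyloxy)phenyl]prop-2-yn-1-yl]oxy}-2-{(3R)-3-[3-(benzyloxy)phenoxy]-3-[3,4-bis(benzyloxy)phenyl]prop-1-yn-1-yl}benzene
Conditions: Cu(MeCN)4BF4 (10 mol%), (R,R)-Ph-pybox (12 mol%), iPr2NEt, MeOH–THF, −20 °C
Reagents that add atoms: none
Why: The same copper-catalysed enantioselective propargylic etherification sets the second (S) centre (future C2') under catalyst control independently of the remote first centre, and combining two catalyst-controlled centres sends most of the minor enantiomers into the separable diastereomer.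

**Step 6**
Reactants: 10 the bis(aryl propargyl ether) of step 5
Product: 12 (2S)-7-(benzyloxy)-4-{(2S)-7-(benzyloxy)-2-[3,4-bis(benzyloxy)phenyl]-2H-chromen-8-yl}-2-[3,4-bis(benzyloxy)phenyl]-2H-chromene, via ring-C'-closed alkynyl chromene 11 (not isolated)
Conditions: [Au(MeCN){P(tBu)2(2-biphenylyl)}]SbF6 (5 mol%), CH2Cl2, 0 °C → rt
Reagents that add atoms: none
Why: Gold-catalysed intramolecular alkyne hydroarylation (6-endo-dig, Friedel–Crafts type), an isomerisation with no by-product, in which the cationic gold π-acid activates each alkyne for attack by the ortho carbon para to the benzyloxy group of the tethered aryl ether, closing ring C' at the terminal alkyne and then ring C at the aryl alkyne in the same flask while the two propargylic stereocentres are spectators and become C2' and C2 unchanged.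

**Step 7**
Reactants: 12 the bis(2H-chromene) of step 6
Product: 14 (2R,3S,4S)-7-(benzyloxy)-4-{(2R,3S)-7-(benzyloxy)-2-[3,4-bis(benzyloxy)phenyl]-3-hydroxy-3,4-dihydro-2H-chromen-8-yl}-2-[3,4-bis(benzyloxy)phenyl]-3,4-dihydro-2H-chromen-3-ol, via bis(3-boryl) adduct 13 (not isolated)
Conditions: BH3·SMe2 (excess), THF, 0 °C → rt; then NaOH, H2O2, H2O, 0 °C → rt
Reagents that add atoms: borane–dimethyl sulfide, [BH3-][S+](C)C (boron in 13; only hydrogen remains in 14); hydrogen peroxide, OO
Why: Hydroboration–oxidation, in which BH3 adds syn across each styrene-type C3=C4 bond from the face anti to the C2 aryl with boron at the non-benzylic C3, and C–B oxidation with retention gives 3-OH trans to ring B and the C4 aryl trans to 3-OH in the upper ring (C3 S, C4 S) and 3'-OH trans to ring B' in the lower ring (C3' S).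

**Step 8**
Reactants: 14 the hexa-O-benzyl ether of step 7
Product: 15 fisetinidol-(4α→8)-fisetinidol (target)
Conditions: H2 (1 atm), Pd(OH)2/C, THF–MeOH–H2O, rt
Reagents that add atoms: none
Why: Catalytic hydrogenolysis of the six benzyl ethers under neutral conditions leaves the interflavan bond, the cyclic benzylic ethers of rings C and C' and all five stereocentres untouched.

## Compound list

1 | 3,4-bis(benzyloxy)benzaldehyde | O=Cc1ccc(OCc2ccccc2)c(OCc2ccccc2)c1 | starting material
2 | ethynylmagnesium bromide | C#C[Mg]Br | starting material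
3 | bromomagnesium 1-[3,4-bis(benzyloxy)phenyl]prop-2-yn-1-olate (racemic) | C#CC(O[Mg]Br)c1ccc(OCc2ccccc2)c(OCc2ccccc2)c1 | intermediate (not isolated)
4 | rac-1-[3,4-bis(benzyloxy)phenyl]prop-2-yn-1-yl acetate | CC(=O)OC(C#C)c1ccc(OCc2ccccc2)c(OCc2ccccc2)c1 | intermediate
5 | 3-(benzyloxy)phenol | Oc1cccc(OCc2ccccc2)c1 | starting material
6 | 1-(benzyloxy)-3-{[(1S)-1-[3,4-bis(benzyloxy)phenyl]prop-2-yn-1-yl]oxy}benzene | C#C[C@H](Oc1cccc(OCc2ccccc2)c1)c1ccc(OCc2ccccc2)c(OCc2ccccc2)c1 | intermediate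
7 | 2-iodoresorcinol (2-iodobenzene-1,3-diol) | Oc1cccc(O)c1I | starting material
8 | 3-(benzyloxy)-2-iodophenol | Oc1cccc(OCc2ccccc2)c1I | intermediate
9 | 3-(benzyloxy)-2-{(3R)-3-[3-(benzyloxy)phenoxy]-3-[3,4-bis(benzyloxy)phenyl]prop-1-yn-1-yl}phenol | Oc1cccc(OCc2ccccc2)c1C#C[C@H](Oc1cccc(OCc2ccccc2)c1)c1ccc(OCc2ccccc2)c(OCc2ccccc2)c1 | intermediate
10 | 1-(benzyloxy)-3-{[(1S)-1-[3,4-bis(benzyloxy)phenyl]prop-2-yn-1-yl]oxy}-2-{(3R)-3-[3-(benzyloxy)phenoxy]-3-[3,4-bis(benzyloxy)phenyl]prop-1-yn-1-yl}benzene | C#C[C@H](Oc1cccc(OCc2ccccc2)c1C#C[C@H](Oc1cccc(OCc2ccccc2)c1)c1ccc(OCc2ccccc2)c(OCc2ccccc2)c1)c1ccc(OCc2ccccc2)c(OCc2ccccc2)c1 | intermediate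
11 | (2S)-7-(benzyloxy)-2-[3,4-bis(benzyloxy)phenyl]-8-{(3R)-3-[3-(benzyloxy)phenoxy]-3-[3,4-bis(benzyloxy)phenyl]prop-1-yn-1-yl}-2H-chromene | C1=Cc2ccc(OCc3ccccc3)c(C#C[C@H](Oc3cccc(OCc4ccccc4)c3)c3ccc(OCc4ccccc4)c(OCc4ccccc4)c3)c2O[C@@H]1c1ccc(OCc2ccccc2)c(OCc2ccccc2)c1 | intermediate (not isolated)
12 | (2S)-7-(benzyloxy)-4-{(2S)-7-(benzyloxy)-2-[3,4-bis(benzyloxy)phenyl]-2H-chromen-8-yl}-2-[3,4-bis(benzyloxy)phenyl]-2H-chromene | C1=Cc2ccc(OCc3ccccc3)c(C3=C[C@@H](c4ccc(OCc5ccccc5)c(OCc5ccccc5)c4)Oc4cc(OCc5ccccc5)ccc34)c2O[C@@H]1c1ccc(OCc2ccccc2)c(OCc2ccccc2)c1 | intermediate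
13 | 3,3'-bis(boryl) analogue of 14 (BH2 in place of each 3-OH, on the face anti to ring B and ring B'; same arrangement at C2, C4 and C2' as in 14) | C(c1ccccc1)Oc1ccc2c(c1)O[C@H](c1ccc(OCc3ccccc3)c(OCc3ccccc3)c1)[C@@H](B)[C@@H]2c1c(OCc3ccccc3)ccc2c1O[C@H](c1ccc(OCc3ccccc3)c(OCc3ccccc3)c1)[C@@H](B)C2 | intermediate (not isolated)
14 | (2R,3S,4S)-7-(benzyloxy)-4-{(2R,3S)-7-(benzyloxy)-2-[3,4-bis(benzyloxy)phenyl]-3-hydroxy-3,4-dihydro-2H-chromen-8-yl}-2-[3,4-bis(benzyloxy)phenyl]-3,4-dihydro-2H-chromen-3-ol | C(c1ccccc1)Oc1ccc2c(c1)O[C@H](c1ccc(OCc3ccccc3)c(OCc3ccccc3)c1)[C@@H](O)[C@@H]2c1c(OCc3ccccc3)ccc2c1O[C@H](c1ccc(OCc3ccccc3)c(OCc3ccccc3)c1)[C@@H](O)C2 | intermediate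
15 | (2R,3S,4S)-2-(3,4-dihydroxyphenyl)-4-[(2R,3S)-2-(3,4-dihydroxyphenyl)-3,7-dihydroxy-3,4-dihydro-2H-chromen-8-yl]-3,4-dihydro-2H-chromene-3,7-diol | Oc1ccc2c(c1)O[C@H](c1ccc(O)c(O)c1)[C@@H](O)[C@@H]2c1c(O)ccc2c1O[C@H](c1ccc(O)c(O)c1)[C@@H](O)C2 | target

## Step count and risks

Total steps: 8. Longest linear sequence: 7 (steps 1, 2, 4, 5, 6, 7, 8); step 3 is a one-step side branch.

**Most likely to fail, 1: step 6 (double gold hydroarylation).** The main danger is that an oxygen of ring A' adds to the gold-activated aryl alkyne, giving a benzofuran with loss or migration of the stabilised propargyl group, before the ring A carbon does. Lesser risks are attack between the two oxygens of ring A (5-benzyloxy isomer) and ionisation at the propargylic centres. The fallback sets out from 9 and closes the rings one at a time with the ring A' oxygen switched off. 9 is acetylated (Ac2O, pyridine) to the aryl acetate F1. Gold hydroarylation under the step 6 conditions then closes ring C alone to give the ring-C-closed chromenyl acetate F2. K2CO3 in MeOH at 0 °C frees the chromenyl phenol F3. Copper-catalysed etherification with 4 as in step 5 gives the ring-C-closed propargyl ether F4. A second gold hydroarylation at its terminal alkyne closes ring C' and comes back to the route at 12.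

**Most likely to fail, 2: step 7 (double hydroboration–oxidation).** The upper alkene is trisubstituted and flanked by a 2,6-dioxygenated aryl group, so it may react slowly or with poor facial control. The lower alkene may give some 4'-ol, and a β-aryloxy borane can ring-open. The fallback sets out from 12 and uses copper-catalysed protoboration in place of borane. CuCl with the carbene 1,3-dimesitylimidazolin-2-ylidene (from its hydrochloride and NaOtBu), B2pin2 and MeOH in THF adds copper and boron syn across each C3=C4 bond, boron at C3 and C3' anti to rings B and B'. Protonation of the benzylic C–Cu bond with retention gives the isolable bis(pinacol boronate) F5, which can be purified from regio- and stereoisomers. NaBO3·4H2O in THF–H2O then oxidises both C–B bonds with retention and comes back to the route at 14.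

**Most likely to fail, 3: step 4 (Sonogashira coupling with the free iodophenol).** The hindered, electron-rich iodide may need warming, and the product 9 is an ortho-alkynylphenol that can cyclise to a benzofuran under palladium/copper/amine, and again under the copper of step 5. The fallback sets out from 8 and never forms a free ortho-alkynylphenol. 8 is etherified with 4 under the step 2 conditions to give the iodoaryl propargyl ether F6. Gold hydroarylation under the step 6 conditions closes ring C' to give the 8-iodo-2H-chromene F7, which no longer carries a terminal alkyne. Sonogashira coupling of F7 with 6 (Pd(PPh3)2Cl2, CuI, Et3N, THF, 40 °C) then comes back to the route at 11. 11 is isolated here and taken through the step 6 conditions, where only ring C remains to be closed, to give 12; step 5 is not needed.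

## Further compounds

F1 | step 6 | 3-(benzyloxy)-2-{(3R)-3-[3-(benzyloxy)phenoxy]-3-[3,4-bis(benzyloxy)phenyl]prop-1-yn-1-yl}phenyl acetate | CC(=O)Oc1cccc(OCc2ccccc2)c1C#C[C@H](Oc1cccc(OCc2ccccc2)c1)c1ccc(OCc2ccccc2)c(OCc2ccccc2)c1
F2 | step 6 | 3-(benzyloxy)-2-{(2S)-7-(benzyloxy)-2-[3,4-bis(benzyloxy)phenyl]-2H-chromen-4-yl}phenyl acetate | CC(=O)Oc1cccc(OCc2ccccc2)c1C1=C[C@@H](c2ccc(OCc3ccccc3)c(OCc3ccccc3)c2)Oc2cc(OCc3ccccc3)ccc12
F3 | step 6 | 3-(benzyloxy)-2-{(2S)-7-(benzyloxy)-2-[3,4-bis(benzyloxy)phenyl]-2H-chromen-4-yl}phenol | Oc1cccc(OCc2ccccc2)c1C1=C[C@@H](c2ccc(OCc3ccccc3)c(OCc3ccccc3)c2)Oc2cc(OCc3ccccc3)ccc12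
F4 | step 6 | (2S)-7-(benzyloxy)-4-[2-(benzyloxy)-6-{[(1S)-1-[3,4-bis(benzyloxy)phenyl]prop-2-yn-1-yl]oxy}phenyl]-2-[3,4-bis(benzyloxy)phenyl]-2H-chromene | C#C[C@H](Oc1cccc(OCc2ccccc2)c1C1=C[C@@H](c2ccc(OCc3ccccc3)c(OCc3ccccc3)c2)Oc2cc(OCc3ccccc3)ccc12)c1ccc(OCc2ccccc2)c(OCc2ccccc2)c1
F5 | step 7 | 3,3'-bis(4,4,5,5-tetramethyl-1,3,2-dioxaborolan-2-yl) analogue of 14 (Bpin in place of each 3-OH, same spatial arrangement at every stereocentre) | C(c1ccccc1)Oc1ccc2c(c1)O[C@H](c1ccc(OCc3ccccc3)c(OCc3ccccc3)c1)[C@@H](B1OC(C)(C)C(C)(C)O1)[C@@H]2c1c(OCc3ccccc3)ccc2c1O[C@H](c1ccc(OCc3ccccc3)c(OCc3ccccc3)c1)[C@@H](B1OC(C)(C)C(C)(C)O1)C2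
F6 | step 4 | 1-(benzyloxy)-3-{[(1S)-1-[3,4-bis(benzyloxy)phenyl]prop-2-yn-1-yl]oxy}-2-iodobenzene | C#C[C@H](Oc1cccc(OCc2ccccc2)c1I)c1ccc(OCc2ccccc2)c(OCc2ccccc2)c1
F7 | step 4 | (2S)-7-(benzyloxy)-2-[3,4-bis(benzyloxy)phenyl]-8-iodo-2H-chromene | C1=Cc2ccc(OCc3ccccc3)c(I)c2O[C@@H]1c1ccc(OCc2ccccc2)c(OCc2ccccc2)c1
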